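**Retrosynthetic overview**

1. Target 16 comes from 15 by chelation-directed cleavage of the peri C5 methyl ether, and 15 from 14 by desilylation.
2. The strategy rests on ring B: a para-hydroquinone (oxygens on C2' and C5') with a methoxyl on C4' and hydrogens on C3' and C6'. This is the oxidation pattern of a 2-silyloxy-4-methoxyfuran (furan C2–O, C4–OMe, ring O) joined to a two-carbon alkyne (C1', C6'). Ring B is therefore cut at C1'–C2' and C5'–C6' into 2-ethynylchromone 10 and silyloxyfuran 12 (from methyl tetronate).
3. Alkyne 10 comes from aldehyde 9 by one-carbon homologation; 9 comes from acetophenone 5 by Claisen condensation with ethyl diethoxyacetate and acid cyclodehydration, which closes ring C.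
4. Acetophenone 5 comes from 1,2,3,4-tetramethoxybenzene by ortho-lithiation/borylation/oxidation and ortho-acylation.
5. Ring order: ring A is bought complete, ring C (pyranone) is closed in step 4, ring B is built last in step 7.

Key step: step 7

Remark: the target has no stereocentre and its C2–C1' axis rotates freely, so it is one achiral compound and no step has to control configuration.

**Route**

Step 1
Reactants: 1 1,2,3,4-tetramethoxybenzene
Product: 4 2,3,4,5-tetramethoxyphenol, via aryllithium 2 (not isolated), via dimethyl arylboronate 3 (not isolated)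
Conditions: n-BuLi, TMEDA, THF, 0 °C; B(OMe)3, –78 °C → rt; then AcOH, 30% H2O2, 0 °C → rt
Reagents that add atoms: hydrogen peroxide, OO (hydroxyl oxygen of 4); for the intermediates only: n-butyllithium, [Li]CCCC (lithium of 2) and trimethyl borate, COB(OC)OC (boron unit of 3)
Why: Methoxy-directed ortho-lithiation can only reach the two equivalent free ring positions, and borylation followed by peroxide oxidation of the aryl boronate (ipso-hydroxylation by 1,2-aryl shift) should give the phenol.

Step 2
Reactants: 4 2,3,4,5-tetramethoxyphenol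
Product: 5 1-(2-hydroxy-3,4,5,6-tetramethoxyphenyl)ethan-1-one
Conditions: AcOH, BF3·OEt2, 80 °C; then H2O/MeOH, 60 °C
Reagents that add atoms: acetic acid, CC(=O)O
Why: BF3-mediated Fries-type ortho-C-acylation of the phenol has only one free ring carbon to go to, the one ortho to the hydroxyl, and the difluoroboron chelate of the product is hydrolysed on work-up.

Step 3
Reactants: 5 1-(2-hydroxy-3,4,5,6-tetramethoxyphenyl)ethan-1-one; 6 ethyl 2,2-diethoxyacetate
Product: 7 4,4-diethoxy-1-(2-hydroxy-3,4,5,6-tetramethoxyphenyl)butane-1,3-dione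
Conditions: LiHMDS (3.3 equiv), THF, –78 °C; then 6, –78 → 0 °C; cold aq. HCl quench
Reagents that add atoms: none
Why: Crossed Claisen condensation, in which the lithium enolate of the phenoxide-ketone attacks the alkoxy-activated, poorly enolisable ester and deprotonation of the β-diketone by the third equivalent of base drives the reaction.

Step 4
Reactants: 7 4,4-diethoxy-1-(2-hydroxy-3,4,5,6-tetramethoxyphenyl)butane-1,3-dione
Product: 9 5,6,7,8-tetramethoxy-4-oxo-4H-chromene-2-carbaldehyde, via diethoxymethylchromone 8 (not isolated)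
Conditions: AcOH, cat. conc. HCl, 50 °C; then 2 M aq. HCl, 50 °C; toluene azeotrope to dry
Reagents that add atoms: water, O
Why: Acid-catalysed cyclodehydration of the 2-hydroxyaryl 1,3-diketone (6-exo-trig hemiketal formation and loss of water, the standard chromone synthesis) closes the pyranone ring, and the same aqueous acid then hydrolyses the diethyl acetal to the aldehyde.

Step 5
Reactants: 9 5,6,7,8-tetramethoxy-4-oxo-4H-chromene-2-carbaldehyde
Product: 10 2-ethynyl-5,6,7,8-tetramethoxy-4H-chromen-4-one
Conditions: (MeO)2P(O)CHN2 (1.3 equiv), t-BuOK (1.25 equiv), THF, –78 °C; then 9, –78 °C → rt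
Reagents that add atoms: dimethyl (diazomethyl)phosphonate, COP(=O)(OC)C=[N+]=[N-]
Why: Seyferth–Gilbert homologation, in which the preformed diazophosphonate anion adds to the aldehyde, Horner–Wadsworth–Emmons-type elimination gives a diazoalkene that loses N2, and 1,2-hydrogen shift of the alkylidene carbene gives the terminal alkyne, while the slight deficit of t-BuOK keeps free alkoxide away from the pyranone and the new conjugated alkyne.

Step 6
Reactants: 11 4-methoxyfuran-2(5H)-one (methyl tetronate)
Product: 12 tert-butyl[(4-methoxyfuran-2-yl)oxy]dimethylsilane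
Conditions: TBSOTf, Et3N, CH2Cl2, 0 °C → rt; non-aqueous work-up, bulb-to-bulb distillation
Reagents that add atoms: tert-butyldimethylsilyl trifluoromethanesulfonate, CC(C)(C)[Si](C)(C)OS(=O)(=O)C(F)(F)F
Why: Soft enolisation of the butenolide at C5 and O-silylation of the dienolate give the aromatic 2-silyloxyfuran, the standard silyloxyfuran formation.

Step 7
Reactants: 10 2-ethynyl-5,6,7,8-tetramethoxy-4H-chromen-4-one; 12 tert-butyl[(4-methoxyfuran-2-yl)oxy]dimethylsilane
Product: 14 2-[2-(tert-butyldimethylsilyloxy)-5-hydroxy-4-methoxyphenyl]-5,6,7,8-tetramethoxy-4H-chromen-4-one, via oxanorbornadiene cycloadduct 13 (not isolated)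
Conditions: 12 (2.5 equiv), toluene, 90 °C, sealed tube, Ar
Reagents that add atoms: none
Why: Proposed new method: 2-silyloxy- and 2-alkoxyfurans are known to add to acetylenic ketones and esters with opening of the 7-oxanorbornadiene to a para-oxygenated phenol, which is the closest known reaction type, but not to an alkyne activated only through the C2=C3 bond of a chromone (a vinylogous ynone). The furan, whose HOMO is largest at C5 because both the 2-silyloxy and the 4-methoxy group push electrons there, should add in a normal-demand, strongly asynchronous [4+2] mode to the alkyne, whose LUMO is largest at the terminal carbon (the δ-position of the enynone), so that C5'–C6' forms ahead of C1'–C2' and ring B closes as a six-membered carbocycle by cycloaddition. In 13 the bridgehead silyl ketal carbon ionises with help from the silyloxy lone pair and vinylogous donation from the ring methoxyl, the oxygen bridge opens, and loss of the former furan C5 proton aromatises the ring, which leaves the bridge oxygen as the C5' hydroxyl and the silyl ether on C2'. No stereocentre is formed in the product, since the two bridgehead centres of racemic 13 vanish on aromatisation. The step needs regioselectivity (furan C5 to the terminal alkyne carbon; the reverse orientation would place the methoxyl on C3') and site selectivity for the alkyne over the pyranone C2=C3 bond; the first should follow from the match of the most nucleophilic furan terminus with the most electrophilic and least hindered alkyne carbon, the second from the poor dienophilicity of the trisubstituted, cyclically conjugated pyranone double bond. If the silyl group moves to the C5' oxygen or is partly lost, the material still converges in step 8.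

Step 8
Reactants: 14 2-[2-(tert-butyldimethylsilyloxy)-5-hydroxy-4-methoxyphenyl]-5,6,7,8-tetramethoxy-4H-chromen-4-one
Product: 15 2-(2,5-dihydroxy-4-methoxyphenyl)-5,6,7,8-tetramethoxy-4H-chromen-4-one
Conditions: KHF2, degassed MeOH, rt, Ar
Reagents that add atoms: none
Why: Fluoride-mediated cleavage of the aryl silyl ether (driven by Si–F bond formation) in a mildly acidic bifluoride medium that should slow air oxidation of the hydroquinone and leave the methyl ethers and the chromone untouched.

Step 9
Reactants: 15 2-(2,5-dihydroxy-4-methoxyphenyl)-5,6,7,8-tetramethoxy-4H-chromen-4-one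
Product: 16 2-(2,5-dihydroxy-4-methoxyphenyl)-5-hydroxy-6,7,8-trimethoxy-4H-chromen-4-one
Conditions: BCl3 (4 equiv), CH2Cl2, –78 → 0 °C; then MeOH, 1 M aq. HCl, rt; Ar
Reagents that add atoms: none
Why: Chelation-controlled Lewis-acid ether cleavage, in which boron bound to the C4 carbonyl activates only the peri C5 methoxyl for chloride attack through a six-membered chelate, while the other methyl ethers should not react at or below 0 °C.

**Compound list**

1 | 1,2,3,4-tetramethoxybenzene | COc1ccc(OC)c(OC)c1OC | starting material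
2 | (2,3,4,5-tetramethoxyphenyl)lithium | [Li]c1cc(OC)c(OC)c(OC)c1OC | intermediate
3 | dimethyl (2,3,4,5-tetramethoxyphenyl)boronate | COB(OC)c1cc(OC)c(OC)c(OC)c1OC | intermediate
4 | 2,3,4,5-tetramethoxyphenol | COc1cc(O)c(OC)c(OC)c1OC | intermediate
5 | 1-(2-hydroxy-3,4,5,6-tetramethoxyphenyl)ethan-1-one | CC(=O)c1c(O)c(OC)c(OC)c(OC)c1OC | intermediate
6 | ethyl 2,2-diethoxyacetate | CCOC(=O)C(OCC)OCC | starting material
7 | 4,4-diethoxy-1-(2-hydroxy-3,4,5,6-tetramethoxyphenyl)butane-1,3-dione | CCOC(OCC)C(=O)CC(=O)c1c(O)c(OC)c(OC)c(OC)c1OC | intermediate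
8 | 2-(diethoxymethyl)-5,6,7,8-tetramethoxy-4H-chromen-4-one | CCOC(OCC)c1cc(=O)c2c(OC)c(OC)c(OC)c(OC)c2o1 | intermediate
9 | 5,6,7,8-tetramethoxy-4-oxo-4H-chromene-2-carbaldehyde | O=Cc1cc(=O)c2c(OC)c(OC)c(OC)c(OC)c2o1 | intermediate
10 | 2-ethynyl-5,6,7,8-tetramethoxy-4H-chromen-4-one | C#Cc1cc(=O)c2c(OC)c(OC)c(OC)c(OC)c2o1 | intermediate
11 | 4-methoxyfuran-2(5H)-one (methyl tetronate) | COC1=CC(=O)OC1 | starting material
12 | tert-butyl[(4-methoxyfuran-2-yl)oxy]dimethylsilane | COc1coc(O[Si](C)(C)C(C)(C)C)c1 | intermediate
13 | 2-[1-(tert-butyldimethylsilyloxy)-5-methoxy-7-oxabicyclo[2.2.1]hepta-2,5-dien-2-yl]-5,6,7,8-tetramethoxy-4H-chromen-4-one (racemic; the bicycle allows one relative configuration only) | COC1=CC2(O[Si](C)(C)C(C)(C)C)OC1C=C2c1cc(=O)c2c(OC)c(OC)c(OC)c(OC)c2o1 | intermediate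
14 | 2-[2-(tert-butyldimethylsilyloxy)-5-hydroxy-4-methoxyphenyl]-5,6,7,8-tetramethoxy-4H-chromen-4-one | COc1cc(O[Si](C)(C)C(C)(C)C)c(-c2cc(=O)c3c(OC)c(OC)c(OC)c(OC)c3o2)cc1O | intermediate
15 | 2-(2,5-dihydroxy-4-methoxyphenyl)-5,6,7,8-tetramethoxy-4H-chromen-4-one | COc1cc(O)c(-c2cc(=O)c3c(OC)c(OC)c(OC)c(OC)c3o2)cc1O | intermediate
16 | 2-(2,5-dihydroxy-4-methoxyphenyl)-5-hydroxy-6,7,8-trimethoxy-4H-chromen-4-one | COc1cc(O)c(-c2cc(=O)c3c(O)c(OC)c(OC)c(OC)c3o2)cc1O | target

**Step count**

Total: 9 steps. Longest linear sequence: 8 steps (steps 1–5, then 7–9); step 6 is a one-step side branch.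

**Steps most likely to fail**

1. Step 7 (proposed new method). The alkyne is activated only through the pyranone double bond, so cycloaddition may be slower than thermal loss or protodesilylation of the furan. Alternatively, the asynchronous addition may stop after the first bond and collapse by silyl transfer to an open-chain butenolide instead of closing the ring. The fallback uses known chemistry only and sets out from acetophenone 5. Commercial methoxyhydroquinone (2-methoxybenzene-1,4-diol) is benzylated (BnBr, K2CO3, DMF) to 1,4-bis(benzyloxy)-2-methoxybenzene F1. Vilsmeier–Haack formylation para to the methoxyl (POCl3, DMF) should give 2,5-bis(benzyloxy)-4-methoxybenzaldehyde F2. Claisen–Schmidt condensation of F2 with 5 (KOH, EtOH) gives the 2'-hydroxychalcone (E)-3-[2,5-bis(benzyloxy)-4-methoxyphenyl]-1-(2-hydroxy-3,4,5,6-tetramethoxyphenyl)prop-2-en-1-one F3. Oxidative cyclisation (cat. I2, DMSO, 120 °C) gives 2-[2,5-bis(benzyloxy)-4-methoxyphenyl]-5,6,7,8-tetramethoxy-4H-chromen-4-one F4. Hydrogenolysis (H2, Pd/C, EtOAc/MeOH) removes both benzyl groups and the route is rejoined at 15, before step 9.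

2. Step 5. The diazophosphonate anion or traces of alkoxide may attack C2 of the pyranone and open the ring, or add to the newly formed conjugated alkyne; hydrate formation of the electron-poor aldehyde may also quench the anion. The fallback sets out from acetophenone 5 and brings the alkyne in with the acyl unit. Steglich esterification with 3-(triisopropylsilyl)propiolic acid (DCC, DMAP, CH2Cl2) gives 2-acetyl-3,4,5,6-tetramethoxyphenyl 3-(triisopropylsilyl)prop-2-ynoate F5. Baker–Venkataraman rearrangement (LiHMDS, THF, –78 °C) gives 1-(2-hydroxy-3,4,5,6-tetramethoxyphenyl)-5-(triisopropylsilyl)pent-4-yne-1,3-dione F6. Acid cyclodehydration (cat. H2SO4, AcOH) gives 5,6,7,8-tetramethoxy-2-[(triisopropylsilyl)ethynyl]-4H-chromen-4-one F7, the bulky silyl group shielding the alkyne from conjugate attack. Buffered desilylation (TBAF, AcOH, THF, 0 °C) rejoins the route at 10.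

3. Step 9. Chemoselectivity may be lost: the aryloxyboron species formed from the two free phenols may cleave the neighbouring C4' methyl ether, the C6 methyl ether may follow the C5 one, or the reaction may stall because the phenols consume the reagent. The fallback sets out from aldehyde 9 and moves the demethylation ahead of ring B, where no hydroquinone or guaiacol unit is present. BCl3 (CH2Cl2, –78 → 0 °C) gives 5-hydroxy-6,7,8-trimethoxy-4-oxo-4H-chromene-2-carbaldehyde F8. Seyferth–Gilbert homologation with a second equivalent of the reagent anion for the phenol gives 2-ethynyl-5-hydroxy-6,7,8-trimethoxy-4H-chromen-4-one F9, whose chelated hydroxyl should also make the alkyne more electrophilic. Cycloaddition with 12 as in step 7 goes through the oxanorbornadiene cycloadduct F10 (not isolated) to 2-[2-(tert-butyldimethylsilyloxy)-5-hydroxy-4-methoxyphenyl]-5-hydroxy-6,7,8-trimethoxy-4H-chromen-4-one F11. Desilylation as in step 8 (KHF2, MeOH) comes back to the route at target 16.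

**Further compounds**

F1 | step 7 | 1,4-bis(benzyloxy)-2-methoxybenzene | COc1cc(OCc2ccccc2)ccc1OCc1ccccc1
F2 | step 7 | 2,5-bis(benzyloxy)-4-methoxybenzaldehyde | COc1cc(OCc2ccccc2)c(C=O)cc1OCc1ccccc1
F3 | step 7 | (E)-3-[2,5-bis(benzyloxy)-4-methoxyphenyl]-1-(2-hydroxy-3,4,5,6-tetramethoxyphenyl)prop-2-en-1-one | COc1cc(OCc2ccccc2)c(/C=C/C(=O)c2c(O)c(OC)c(OC)c(OC)c2OC)cc1OCc1ccccc1
F4 | step 7 | 2-[2,5-bis(benzyloxy)-4-methoxyphenyl]-5,6,7,8-tetramethoxy-4H-chromen-4-one | COc1cc(OCc2ccccc2)c(-c2cc(=O)c3c(OC)c(OC)c(OC)c(OC)c3o2)cc1OCc1ccccc1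
F5 | step 5 | 2-acetyl-3,4,5,6-tetramethoxyphenyl 3-(triisopropylsilyl)prop-2-ynoate | CC(=O)c1c(OC(=O)C#C[Si](C(C)C)(C(C)C)C(C)C)c(OC)c(OC)c(OC)c1OC
F6 | step 5 | 1-(2-hydroxy-3,4,5,6-tetramethoxyphenyl)-5-(triisopropylsilyl)pent-4-yne-1,3-dione | CC(C)[Si](C#CC(=O)CC(=O)c1c(O)c(OC)c(OC)c(OC)c1OC)(C(C)C)C(C)C
F7 | step 5 | 5,6,7,8-tetramethoxy-2-[(triisopropylsilyl)ethynyl]-4H-chromen-4-one | CC(C)[Si](C#Cc1cc(=O)c2c(OC)c(OC)c(OC)c(OC)c2o1)(C(C)C)C(C)C
F8 | step 9 | 5-hydroxy-6,7,8-trimethoxy-4-oxo-4H-chromene-2-carbaldehyde | O=Cc1cc(=O)c2c(O)c(OC)c(OC)c(OC)c2o1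
F9 | step 9 | 2-ethynyl-5-hydroxy-6,7,8-trimethoxy-4H-chromen-4-one | C#Cc1cc(=O)c2c(O)c(OC)c(OC)c(OC)c2o1
F10 | step 9 | 2-[1-(tert-butyldimethylsilyloxy)-5-methoxy-7-oxabicyclo[2.2.1]hepta-2,5-dien-2-yl]-5-hydroxy-6,7,8-trimethoxy-4H-chromen-4-one (racemic) | COC1=CC2(O[Si](C)(C)C(C)(C)C)OC1C=C2c1cc(=O)c2c(O)c(OC)c(OC)c(OC)c2o1
F11 | step 9 | 2-[2-(tert-butyldimethylsilyloxy)-5-hydroxy-4-methoxyphenyl]-5-hydroxy-6,7,8-trimethoxy-4H-chromen-4-one | COc1cc(O[Si](C)(C)C(C)(C)C)c(-c2cc(=O)c3c(O)c(OC)c(OC)c(OC)c3o2)cc1O
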